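Cuts: the two aryl–allyl bonds C6–C1'' (ring A) and C3'–C1''' (ring B) are cut together in the last step. Behind them, the saturated C2–C3 bond of ring C is traced back to the C2=C3 double bond of genistein.
Forward order: rings A, B and C all arrive with genistein. Ring C is reduced first, prenol is converted separately into its diphosphate, and both C5 chains are then joined to the unprotected isoflavanone in one pot.
Enabling feature: C6 is the CH between the 5-OH and 7-OH of the phloroglucinol-type ring A, and C3' is the CH ortho to the 4'-OH of ring B. Both are phenol-activated carbons that can trap an enzyme-held dimethylallyl cation, and the free OH groups anchor the substrate in the active sites.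
Stereochemistry: the only centre, C3 (R), comes from face-selective protonation of C3 during the enzymatic reduction of C2=C3. After that it is only preserved (pH below 7, no base, no strong acid).

Key step: step 3

Assumption: the recombinant enzymes (DZNR, choline kinase, IPK, 7-DMATS, NovQ) come from routine E. coli expression of synthetic genes and count as catalysts, and all phosphate esters are drawn as free acids although they are handled as salts near neutral pH.

Step 1
Reactants: 1 genistein (5,7,4'-trihydroxyisoflavone)
Product: 2 (3R)-dihydrogenistein [(3R)-5,7,4'-trihydroxyisoflavanone]
Conditions: daidzein reductase (DZNR of Slackia isoflavoniconvertens, E. coli cell-free extract), NADP+ (cat.), D-glucose (1.5 equiv), glucose dehydrogenase, KPi pH 6.5, 5% DMSO, N2, 30 °C; then pH 5, EtOAc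
Reagents that add atoms: none
Why: This is a flavin-dependent ene-reductase (old-yellow-enzyme-type) conjugate reduction of C2=C3–C4=O, which this bacterial enzyme family is known to perform on daidzein and genistein: the reduced flavin delivers hydride to C2 and an active-site acid protonates C3 from one face only, which should set 3R, and the absence of the partner racemase and the slightly acidic buffer should preserve it.

Step 2
Reactants: 3 prenol (3-methylbut-2-en-1-ol)
Product: 5 dimethylallyl diphosphate (DMAPP; kept as the triammonium salt), via dimethylallyl phosphate 4 (not isolated)
Conditions: choline kinase (S. cerevisiae), isopentenyl phosphate kinase (A. thaliana), ATP (5 mol%), acetyl phosphate (2.5 equiv), acetate kinase, MgCl2, HEPES pH 7.5, 30 °C; ultrafiltration, anion exchange (NH4HCO3 gradient), lyophilisation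
Reagents that add atoms: acetyl phosphate (lithium potassium salt; phosphoryl donor relayed through ATP), CC(=O)OP(=O)(O)O
Why: Two sequential ATP-dependent kinase phosphorylations (the isopentenol-utilisation pair) build the diphosphate on the intact primary allylic oxygen, so the labile allylic C–O bond is never activated, and acetate kinase with acetyl phosphate regenerates ATP and drives both transfers.

Step 3
Reactants: 2 (3R)-dihydrogenistein; 5 dimethylallyl diphosphate (two equivalents consumed)
Product: 8 (3R)-5,7,4'-trihydroxy-6,3'-diprenylisoflavanone (target), via (3R)-6-prenyldihydrogenistein 6 (not isolated), via (3R)-3'-prenyldihydrogenistein 7 (not isolated)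
Conditions: 7-DMATS (Aspergillus fumigatus) + NovQ (Streptomyces niveus), 5 (3 equiv, in portions), MOPS pH 6.8, CaCl2 (5 mM), 5% DMSO, 30 °C, ≤ 12 h; then pH 5.5, EtOAc; reversed-phase chromatography (MeCN/H2O, 0.1% HCO2H); chiral HPLC check
Reagents that add atoms: none
Why: In each enzyme, basic residues grip the diphosphate of 5 and promote heterolysis of its allylic C1–O bond, the dimethylallyl cation is shielded by aromatic side chains and held over a single arene CH of the bound flavonoid, that carbon attacks C1 of the cation, and loss of the ring proton from the arenium ion restores aromaticity. This is the enzymatic Friedel–Crafts alkylation of the aromatic prenyltransferase class, known for C6-dimethylallylation of 5,7-dihydroxyflavanones and -isoflavones with the DMATS-type enzyme and for ortho-dimethylallylation of 4-hydroxyphenyl rings (native 4-hydroxyphenylpyruvate and ring B of flavonoids) with the ABBA-type enzyme; compound 2 shares its 5,7-dihydroxychroman-4-one half with the first acceptor set and its 4-hydroxyphenyl group on an sp3 carbon next to a ketone with the second. No ring is closed and no stereocentre is formed; C3 is a spectator whose R configuration should persist because enolisation of the C4 ketone should be slow at pH 6.8, 30 °C and within the limited run time. The step needs C6 over C8 and over the three phenolic oxygens, ring B in the presence of the far more nucleophilic ring A, and attack on C1 rather than C3 of the allyl cation; the substrate supplies the chelated 5-OH/C4=O pair and the 7-OH flanking C6, and the 4'-OH next to C3', as hydrogen-bond anchors, and each pocket uses them to present only its own CH to the cation. C3' and C5' interconvert by rotation about C3–C1', so ring B can give only one C-prenyl isomer. Because the two enzymes act on different rings, either monoprenyl compound (6 or 7) is a substrate for the other enzyme and both orders converge on 8.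

Compound list
1 | genistein | O=c1c(-c2ccc(O)cc2)coc2cc(O)cc(O)c12 | starting material
2 | (3R)-dihydrogenistein | Oc1ccc([C@@H]2COc3cc(O)cc(O)c3C2=O)cc1 | intermediate
3 | prenol | CC(C)=CCO | starting material
4 | dimethylallyl phosphate | CC(C)=CCOP(=O)(O)O | intermediate
5 | dimethylallyl diphosphate (DMAPP) | CC(C)=CCOP(=O)(O)OP(=O)(O)O | intermediate
6 | (3R)-6-prenyldihydrogenistein | Oc1ccc([C@@H]2COc3cc(O)c(CC=C(C)C)c(O)c3C2=O)cc1 | intermediate
7 | (3R)-3'-prenyldihydrogenistein | CC(C)=CCc1cc([C@@H]2COc3cc(O)cc(O)c3C2=O)ccc1O | intermediate
8 | (3R)-5,7,4'-trihydroxy-6,3'-diprenylisoflavanone | CC(C)=CCc1cc([C@@H]2COc3cc(O)c(CC=C(C)C)c(O)c3C2=O)ccc1O | target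

Total step count: 3. Longest linear sequence: 2 (1 → 2 → 8, or 3 → 5 → 8).

Steps most likely to fail

1. Step 3.
- Risk: one enzyme may turn over the non-planar isoflavanone, or a monoprenylated intermediate, too slowly, so that the reaction stalls halfway. Alkylation may leak to the 4'-oxygen or to C8. A prolonged incubation may erode C3 by enolisation.
- Fallback: it sets out from 2 (with prenol 3) and returns at 8. Mitsunobu etherification of the two non-chelated phenols of 2 with 3 (PPh3, DIAD, THF, 0 °C) should give (3R)-5-hydroxy-7,4'-bis(prenyloxy)isoflavanone F1 without exposing C3 to base. Stirring it with montmorillonite K10 in CH2Cl2 at 0 °C to room temperature should move each prenyl group from oxygen to an ortho carbon by the clay-promoted [1,3]-shift of aryl prenyl ethers. Ring B can only deliver C3'. Ring A delivers C6 and C8 products, from which 8 is separated by reversed-phase HPLC.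

2. Step 1.
- Risk: oxygen may inactivate the iron–sulfur flavoenzyme, the low solubility of 1 may limit conversion, and C3 may partly racemise in the buffer.
- Fallback: it sets out from 1 and returns at 2. Catalytic transfer hydrogenation (Pd/C, HCO2NH4, MeOH) should give racemic dihydrogenistein F2. This is resolved by preparative HPLC on a polysaccharide chiral phase (hexane/EtOH, 0.1% AcOH) into 2 and (3S)-dihydrogenistein F3. The latter is re-equilibrated with a trace of Et3N in MeOH and recycled through the column.

3. Step 2.
- Risk: the cascade may stall at the monophosphate stage, acetyl phosphate may hydrolyse before transfer, and the allylic diphosphate may solvolyse during ion exchange and drying.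
- Fallback: it sets out from 3 and returns at 5. Bromination (PBr3, Et2O, 0 °C) should give prenyl bromide F4. SN2 displacement with tris(tetrabutylammonium) hydrogen diphosphate in MeCN at room temperature follows, then cation exchange to the ammonium form and cellulose chromatography to give 5.

Further compounds
F1 | step 3 | (3R)-5-hydroxy-7,4'-bis(prenyloxy)isoflavanone | CC(C)=CCOc1ccc([C@@H]2COc3cc(OCC=C(C)C)cc(O)c3C2=O)cc1
F2 | step 1 | racemic dihydrogenistein | Oc1ccc(C2COc3cc(O)cc(O)c3C2=O)cc1
F3 | step 1 | (3S)-dihydrogenistein | Oc1ccc([C@H]2COc3cc(O)cc(O)c3C2=O)cc1
F4 | step 2 | prenyl bromide | CC(C)=CCBr
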